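The two phenolic carbons, C1 of the monobromo ring A and C2 of the dibromo ring B (ring B counted from its ether carbon C1), both sit ortho to the bridging oxygen. Each hydroxyl is therefore traced back to a formyl group. The formyl group on ring B first activates an ortho fluoride so that the two brominated rings can be joined by SNAr. A single peracid treatment of the resulting diaryl ether dialdehyde (one CHO ortho to oxygen on each ring, all three bromines already in place) then turns both C–CHO bonds into C–O bonds as formate esters. Formate methanolysis completes the four-step synthesis.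

Key step: step 3

Remark: the target has no stereogenic centre and its diaryl ether axis is not configurationally stable, so it is treated as achiral and no stereocontrol is needed.

Step 1
Reactants: 1 1,2-dibromo-3-fluorobenzene
Product: 4 3,4-dibromo-2-fluorobenzaldehyde, via aryllithium 2 (not isolated), via lithium hemiaminal alkoxide 3 (not isolated)
Conditions: LDA (1.1 equiv, commercial solution), THF, −78 °C, 1 added to the base; DMF (1.5 equiv), −78 °C; 1 M HCl, −78 °C → rt
Reagents that add atoms: N,N-dimethylformamide, CN(C)C=O
Why: Directed ortho-metalation: the C–H next to fluorine (C4 of 1) is the most acidic site, so kinetic deprotonation by LDA at −78 °C with the arene added to the base, formylation of aryllithium 2 with DMF and acidic collapse of the hemiaminal alkoxide 3 should give 4 before bromine migration or LiF elimination can compete.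

Step 2
Reactants: 4 3,4-dibromo-2-fluorobenzaldehyde (1.1 equiv); 5 4-bromo-2-hydroxybenzaldehyde
Product: 6 3,4-dibromo-2-(5-bromo-2-formylphenoxy)benzaldehyde
Conditions: K2CO3 (1.5 equiv), DMF, 90 °C, N2
Reagents that add atoms: none
Why: Nucleophilic aromatic substitution (addition–elimination): the phenoxide of 5 adds to the fluorine-bearing carbon of 4, the ortho formyl group stabilises the Meisenheimer adduct, and fluoride leaves much faster than any bromide, as in the known coupling of salicylaldehydes with 2-fluorobenzaldehydes.

Step 3
Reactants: 6 3,4-dibromo-2-(5-bromo-2-formylphenoxy)benzaldehyde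
Product: 8 3,4-dibromo-2-(5-bromo-2-formyloxyphenoxy)phenyl formate, via monoformate aldehyde 7 (not isolated)
Conditions: mCPBA (3 equiv), KH2PO4, CH2Cl2, 0 → 40 °C
Reagents that add atoms: meta-chloroperoxybenzoic acid (mCPBA), O=C(OO)c1cccc(Cl)c1
Why: Each aldehyde adds mCPBA to give a Criegee peroxyhemiacetal, whose aryl group shifts from carbon to the proximal peroxide oxygen as m-chlorobenzoate leaves, so C1 of ring A and C2 of ring B each exchange a C–C bond for a C–O bond and emerge as formate esters. This is the Baeyer–Villiger (Dakin-type) oxidation of ortho-alkoxy- and ortho-aryloxybenzaldehydes to aryl formates, a known reaction class that extends to brominated diaryl ether aldehydes. No ring is closed and no stereocentre is created. The selectivity needed is aryl over hydride migration in both Criegee adducts (formate, not carboxylic acid), and it is hardest to secure on the dibromo ring B. The lone pair of the ortho ether oxygen stabilises the positive charge developing on each migrating ipso carbon, and the weakly acidic, water-poor KH2PO4/CH2Cl2 medium favours the aryl shift and keeps the formates from hydrolysing to phenols that the peracid could over-oxidise. The less electron-poor ring A is expected to react first, giving monoformate 7, which excess peracid should carry on to 8.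

Step 4
Reactants: 8 3,4-dibromo-2-(5-bromo-2-formyloxyphenoxy)phenyl formate
Product: 9 3,4-dibromo-2-(5-bromo-2-hydroxyphenoxy)phenol
Conditions: K2CO3 (0.2 equiv), MeOH, 0 °C → rt; then dilute HCl
Reagents that add atoms: none
Why: Base-catalysed transesterification: aryl formates are among the most labile esters and are cleaved by methanol with a trace of carbonate, conditions under which the diaryl ether and the three aryl bromides are inert.

Compound list
1 | 1,2-dibromo-3-fluorobenzene | Fc1cccc(Br)c1Br | starting material
2 | (3,4-dibromo-2-fluorophenyl)lithium | [Li]c1ccc(Br)c(Br)c1F | intermediate (not isolated)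
3 | lithium (3,4-dibromo-2-fluorophenyl)(dimethylamino)methanolate, racemic and transient | [Li]OC(N(C)C)c1ccc(Br)c(Br)c1F | intermediate (not isolated)
4 | 3,4-dibromo-2-fluorobenzaldehyde | O=Cc1ccc(Br)c(Br)c1F | intermediate
5 | 4-bromo-2-hydroxybenzaldehyde | O=Cc1ccc(Br)cc1O | starting material
6 | 3,4-dibromo-2-(5-bromo-2-formylphenoxy)benzaldehyde | O=Cc1ccc(Br)cc1Oc1c(C=O)ccc(Br)c1Br | intermediate
7 | 4-bromo-2-(2,3-dibromo-6-formylphenoxy)phenyl formate | O=COc1ccc(Br)cc1Oc1c(C=O)ccc(Br)c1Br | intermediate (not isolated)
8 | 3,4-dibromo-2-(5-bromo-2-formyloxyphenoxy)phenyl formate | O=COc1ccc(Br)cc1Oc1c(OC=O)ccc(Br)c1Br | intermediate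
9 | 3,4-dibromo-2-(5-bromo-2-hydroxyphenoxy)phenol | Oc1ccc(Br)cc1Oc1c(O)ccc(Br)c1Br | target

Total step count: 4. Longest linear sequence: 4 steps (1 → 4 → 6 → 8 → 9); 5 is purchased.

Steps most likely to fail

1. Step 3. Hydride instead of aryl migration in the Criegee adduct of the ring-B aldehyde would lead to a carboxylic acid, or the oxidation could stall after the first formyl group. The fallback sets out from 6 and rejoins the route at 9; it replaces each formyl group by an acetyl group, so that methyl, a poor migrating group, competes with aryl in place of hydrogen. Addition of MeMgBr (THF, 0 °C) to both aldehydes of 6 should give 1-{4-bromo-2-[2,3-dibromo-6-(1-hydroxyethyl)phenoxy]phenyl}ethan-1-ol F1 as a diastereomer mixture of no consequence. Dess–Martin oxidation should give 1-[2-(2-acetyl-5-bromophenoxy)-3,4-dibromophenyl]ethan-1-one F2. Baeyer–Villiger oxidation with trifluoroperacetic acid (TFAA, urea–H2O2, Na2HPO4, CH2Cl2) should then give 2-(2-acetoxy-5-bromophenoxy)-3,4-dibromophenyl acetate F3 by aryl migration. Methanolysis (K2CO3, MeOH) of F3 releases 9.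

2. Step 2. The chelated, electron-poor salicylaldehyde phenoxide may add only slowly to a fluoride flanked by CHO and Br; at the temperature then required, displacement of the para-activated bromides (oligomeric ethers) and base-induced aldehyde degradation could take over. The fallback sets out from 5 and rejoins at 6; it masks the formyl group of the nucleophile, which makes the phenoxide more electron-rich and removes the para activation of its own bromide. Acetalisation of 5 (ethylene glycol, TsOH, toluene, Dean–Stark) should give 5-bromo-2-(1,3-dioxolan-2-yl)phenol F4. SNAr of F4 with 4 (Cs2CO3, DMF, 70 °C) should give 3,4-dibromo-2-[5-bromo-2-(1,3-dioxolan-2-yl)phenoxy]benzaldehyde F5. Acetal hydrolysis (1 M HCl, THF, rt) of F5 gives 6.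

3. Step 1. While the aryllithium waits for the electrophile, bromine migration (halogen dance) or loss of LiF to an aryne could scramble or destroy it. The fallback sets out from 1 and rejoins at 4; it traps the carbanion as it forms and brings in the formyl group by halogen–magnesium exchange. LDA added to a mixture of 1 and TMSCl in THF at −78 °C (in situ quench) should give (3,4-dibromo-2-fluorophenyl)trimethylsilane F6. Ipso-iododesilylation (ICl, CH2Cl2) should give 1,2-dibromo-3-fluoro-4-iodobenzene F7. Selective iodine–magnesium exchange (iPrMgCl·LiCl, THF, −40 °C) should give (3,4-dibromo-2-fluorophenyl)magnesium chloride F8, which is not isolated and is formylated with DMF to give 4 after acidic work-up.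

Further compounds
F1 | step 3 | 1-{4-bromo-2-[2,3-dibromo-6-(1-hydroxyethyl)phenoxy]phenyl}ethan-1-ol (diastereomer mixture) | CC(O)c1ccc(Br)cc1Oc1c(C(C)O)ccc(Br)c1Br
F2 | step 3 | 1-[2-(2-acetyl-5-bromophenoxy)-3,4-dibromophenyl]ethan-1-one | CC(=O)c1ccc(Br)cc1Oc1c(C(C)=O)ccc(Br)c1Br
F3 | step 3 | 2-(2-acetoxy-5-bromophenoxy)-3,4-dibromophenyl acetate | CC(=O)Oc1ccc(Br)cc1Oc1c(OC(C)=O)ccc(Br)c1Br
F4 | step 2 | 5-bromo-2-(1,3-dioxolan-2-yl)phenol | Oc1cc(Br)ccc1C1OCCO1
F5 | step 2 | 3,4-dibromo-2-[5-bromo-2-(1,3-dioxolan-2-yl)phenoxy]benzaldehyde | O=Cc1ccc(Br)c(Br)c1Oc1cc(Br)ccc1C1OCCO1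
F6 | step 1 | (3,4-dibromo-2-fluorophenyl)trimethylsilane | C[Si](C)(C)c1ccc(Br)c(Br)c1F
F7 | step 1 | 1,2-dibromo-3-fluoro-4-iodobenzene | Fc1c(I)ccc(Br)c1Br
F8 | step 1 | (3,4-dibromo-2-fluorophenyl)magnesium chloride | Cl[Mg]c1ccc(Br)c(Br)c1F
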